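**Atom labels.** Upper unit: O1, C2, C3, C4, C4a–C8a (pyran ring C, benzo ring A, pyrogallol ring B on C2). Central pyrogallol ring: E1–E6 (E1 bonded to C2'', E2 to C4, oxygens on E3–E5, H on E6). Lower unit: doubly primed flavan numbering (pyran ring F, benzo ring D). Ar* stands for 3,4,5-tris(benzyloxy)-2-{(2R,3S,4S)-3,7-bis(benzyloxy)-2-[3,4,5-tris(benzyloxy)phenyl]chroman-4-yl}phenyl, that is, perbenzylated ring E carrying the upper flavan on E2.

## Analysis of the target

The target is a biflavonoid in which two 2-arylchromane units share one aromatic ring: ring E is both the 2-aryl group of the lower flavan-3,4-diol and the 4-aryl substituent of the upper flavan-3-ol. It has six stereocentres in two clusters. In ring C, C2 (R), C3 (S) and C4 (S) are 2,3-trans-3,4-trans, so ring B and ring E are cis to each other and both trans to O3. In ring F, C2'' (R), C3'' (S) and C4'' (S) are 2,3-trans-3,4-cis. The clusters communicate only through the E2–E1 edge, so C4 and C2'' are 1,4-related and neither can be trusted to set the other; each unit needs its own control, or a separable pair of diastereomers. Sensitive features are the eight phenolic hydroxyls on oxidisable pyrogallol and resorcinol-type rings, the benzylic C4''–OH (its cation is stabilised by O1'' and O7''), the doubly benzylic C4–E2 bond, and the aryl ether bonds O1–C2 and O1''–C2'', which open under base while a C4 or C4'' carbonyl is present. The hard part is ring E, a pentasubstituted benzene whose neighbouring carbons E1 and E2 each carry a stereogenic benzylic carbon of a different pyran ring, beside the E3 oxygen. The plan rests on ring F being an ordinary flavonoid pyran ring: O1''–C2'' can be closed as in biosynthesis, by conjugate addition of the ring D phenol to a chalcone whose β-carbon sits on E1, and the C4'' carbonyl left behind then delivers O3'' and the C4'' carbinol.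

## Retrosynthetic reasoning

**30 to 29.** The nine O–benzyl bonds are cut last. Benzyl is the only phenol protection that leaves under neutral conditions, which the acid-labile C4''–OH and the air-sensitive pyrogallols require. The forward step must remove nine benzyl groups without touching the benzylic C–O bonds of rings C and F.

**29 to 28 to 26 to 25.** The C4''–H bond and the C3''–O bond are removed in turn, which returns the flavanone 25. Both hydroxyls hang on the one carbonyl that ring closure leaves: enol ether oxidation of 26 places O3'' trans to ring E, and a hindered hydride then reduces the ketone of 28 from the face away from O3'' to give the cis diol. This mirrors the hydroxylase and reductase of the pathway and avoids a separate oxygenated lower building block.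

**25 to 24 (key disconnection).** O1''–C2'' is cut, opening ring F to the 2'-hydroxychalcone 24. This is preferred to any C–C cut at the crowded E1 position because it reduces the whole lower unit to a formyl group on E1 plus a methyl ketone, and because the closure is intramolecular, which tolerates the bulk beside E1. The forward reaction must close a six-membered ring by phenol addition to the enone and fix C2'' as (S) in the flavanone.

**24 to 21 + 22.** The Cα=Cβ bond is cut by a retro-aldol condensation, giving aldehyde 21 (the complete upper unit) and the commercial acetophenone 22. This is the most convergent point of the route: all of ring D and C4'' arrive in one step.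

**21 to 20 to 19.** The formyl group is carried as a cyclic acetal, and O3 is benzylated before the acetal is opened. A free O3 would form a six-membered lactol with the E1 aldehyde, and later it could add to the enone of 24 in competition with the phenol.

**19 to 17.** C3–O and C4–H are removed together, leading to the 4-aryl-2H-chromene 17. Syn hydroboration on the face away from ring B gives all three relative configurations of ring C from the single stereocentre C2, so no separate control of C3 and C4 is needed.

**17 to 16 + 7.** The C4–E2 bond is cut between an sp2 carbon and the aryl ring, giving enol triflate 16 and arylboronate 7. Making this most hindered bond by cross-coupling while C4 is still planar, and with a small ring E fragment, is safer than a cationic arylation at C4, which could also be attacked by ring A of a second molecule.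

**16 to 14 to 9 + 13.** The triflate comes from flavanone 14, and the C2–ring B bond is cut to chromone 9 and boronic acid 13. Catalytic asymmetric conjugate arylation sets C2, the stereocentre from which the rest of the upper unit follows.

**Building blocks.** Boronate 7 comes from 4 by halogen–metal exchange, 4 from 3 by acetalisation, 3 from 2 by bromination ortho to the formyl group (which defines E2), and 2 from commercial 1. Chromone 9 comes from 8, and 13 from bromide 10. The formyl carbon of 1 is the future C2''.

## Alternatives that were turned down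

**Alternative 1:** Both carbon substituents of ring E are cut at once, E1–C (the future C2'') and E2–C4. This leads to the aryne precursor 3,4,5-tris(benzyloxy)-2-(trimethylsilyl)phenyl trifluoromethanesulfonate A2, an isocyanide as one-carbon unit, and 4-(benzyloxy)-2-(methoxymethoxy)benzaldehyde A3 as ring A. In the forward step fluoride releases the aryne from A2 and the isocyanide carbon adds at E1, remote from the E3 oxygen. The E2 anion then adds to the aldehyde of A3, the alkoxide closes on the nitrilium carbon, and aqueous acid gives the racemic phthalide A1.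
- For it: one operation installs both ortho carbons with the correct regiochemistry and makes the hindered E2–C4 bond without a metal catalyst. On that single bond it is at least as direct as the triflate coupling chosen here.
- Against it: A1 contains neither pyran ring and none of the six stereocentres in usable form. Its only stereocentre is racemic and would have to be ionised again to attach C3. The lactone carbon needs redox adjustment before it can become C2'', and A2 itself takes several steps.
- Comparison: the regiochemical problem it solves does not exist in the chosen route, where the E1 carbon is already present in 1 and bromination of 2 marks E2. The chosen route makes the E2–C4 bond in step 9 and has ring C complete, with its three stereocentres, one step later.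

**Alternative 2:** The two C–O bonds of the lower diol are cut, leading to (2S)-7-(benzyloxy)-2-[2-bromo-3,4,5-tris(benzyloxy)phenyl]-2H-chromene A4. The forward step is an OsO4-catalysed syn dihydroxylation of A4 on the face away from ring E, giving the 2,3-trans-3,4-cis diol A5.
- For it: syn addition makes the 3'',4''-cis relationship stereospecific, and attack anti to the C2'' aryl group is dependable. On this point it is stronger than the ketone reduction of step 17, whose cis selectivity rests on reagent bulk.
- Against it: no ring closes and C2'' must already be present in A4 as one enantiomer, although 2-aryl-2H-chromenes can racemise by electrocyclic ring opening. The hindered E2–C4 bond is left for the end, where the bromide of A5 (flanked by a benzyloxy group and the chromanyl group) must be coupled to a complete upper fragment. Ring C would then have to be hydroborated in the presence of the protected lower diol.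
- Comparison: the chosen route forms the hindered bond early with a small partner and closes ring F intramolecularly afterwards. It keeps this dihydroxylation in reserve as the fallback for step 17.

**Alternative 3:** Ring C is cut at C3–C4 and O1–C2, leading to the racemic benzhydrol 5-(benzyloxy)-2-{[6-bromo-2,3,4-tris(benzyloxy)phenyl](hydroxy)methyl}phenol A6 and the ring B (E)-styrylboronate A7. A chiral BINOL-derived phosphoric acid would dehydrate A6 to an ortho-quinone methide, which adds A7 in an endo [4+2] cycloaddition. Oxidation of the C3–B bond with retention gives the flavan-3-ol A8.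
- For it: one catalytic step builds ring C and all three of its stereocentres from simple pieces, against four steps (7 to 10) here. In step count for the upper unit it is clearly stronger.
- Against it: the quinone methide carries a doubly ortho-substituted aryl group on its methide carbon, so its geometry and the endo/exo preference that decide 3,4-trans are uncertain. A β-boryl styrene such as A7 is a weak partner for an electron-poor heterodiene. The absolute sense of induction would have to be found by trial on a step that must deliver three centres at once. A8 still needs bromine-to-formyl exchange before it joins the same endgame.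
- Comparison: the chosen route spends more steps, but each one sets its stereocentre by an understood element (catalyst for C2, syn hydroboration for C3 and C4). The uncertainty is kept for the ring F closure, where failure costs only a separation and a recycle.

Key step: step 14

**Assumptions.** Bromide 10 is taken as a catalogue compound. The ligand in step 7 is named in the enantiomeric form expected to give the stated configuration; if a trial shows the opposite sense, the antipodal ligand is used with nothing else changed. The catalyst in step 14 is defined as the pseudo-enantiomer that gives the (2S)-flavanone 25 in a trial.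

## Route

Step 1
Reactants: 1 3,4,5-trihydroxybenzaldehyde
Product: 2 3,4,5-tris(benzyloxy)benzaldehyde
Conditions: BnBr (3.3 equiv), K2CO3, DMF, 60 °C, argon
Reagents that add atoms: benzyl bromide, BrCc1ccccc1
Why: Williamson etherification of the three phenols; the aldehyde is inert to carbonate, and argon protects the pyrogallol until it is alkylated.

Step 2
Reactants: 2 3,4,5-tris(benzyloxy)benzaldehyde
Product: 3 2-bromo-3,4,5-tris(benzyloxy)benzaldehyde
Conditions: N-bromosuccinimide (1.05 equiv), DMF, 0 °C → rt, dark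
Reagents that add atoms: N-bromosuccinimide, O=C1CCC(=O)N1Br
Why: Electrophilic aromatic bromination; the two free ring positions are equivalent and each is ortho and para to a benzyloxy group, so one bromine enters next to the formyl group and defines E2, while the benzyl rings are far less activated.

Step 3
Reactants: 3 2-bromo-3,4,5-tris(benzyloxy)benzaldehyde
Product: 4 2-[2-bromo-3,4,5-tris(benzyloxy)phenyl]-1,3-dioxolane
Conditions: HOCH2CH2OH, p-TsOH (cat.), toluene, reflux, azeotropic removal of water
Reagents that add atoms: ethane-1,2-diol, OCCO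
Why: Acid-catalysed acetalisation driven by water removal; the dioxolane masks the future C2'' carbon against the organolithium, borane and hydride base used later.

Step 4
Reactants: 4 2-[2-bromo-3,4,5-tris(benzyloxy)phenyl]-1,3-dioxolane
Product: 7 2-[3,4,5-tris(benzyloxy)-2-(4,4,5,5-tetramethyl-1,3,2-dioxaborolan-2-yl)phenyl]-1,3-dioxolane, via aryllithium 5 (not isolated), via lithium borate complex 6 (not isolated)
Conditions: n-BuLi (1.05 equiv), THF, −78 °C; then 2-isopropoxy-4,4,5,5-tetramethyl-1,3,2-dioxaborolane, −78 °C → rt; aq. NH4Cl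
Reagents that add atoms: 2-isopropoxy-4,4,5,5-tetramethyl-1,3,2-dioxaborolane, CC(C)OB1OC(C)(C)C(C)(C)O1
Why: Bromine–lithium exchange is faster than benzylic deprotonation at −78 °C and the aryllithium is held by the flanking oxygen atoms; borylation through the ate complex gives a pinacol boronate that survives chromatography.

Step 5
Reactants: 8 7-hydroxy-4H-chromen-4-one
Product: 9 7-(benzyloxy)-4H-chromen-4-one
Conditions: BnBr, K2CO3, acetone, reflux
Reagents that add atoms: benzyl bromide, BrCc1ccccc1
Why: Williamson etherification of the acidic 7-hydroxyl; carbonate in acetone does not open the pyranone ring.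

Step 6
Reactants: 10 5-bromo-1,2,3-tris(benzyloxy)benzene
Product: 13 [3,4,5-tris(benzyloxy)phenyl]boronic acid, via aryllithium 11 (not isolated), via lithium triisopropoxyborate complex 12 (not isolated)
Conditions: n-BuLi, THF, −78 °C; then B(OiPr)3, −78 °C → rt; 1 M HCl
Reagents that add atoms: triisopropyl borate, CC(C)OB(OC(C)C)OC(C)C; water, O
Why: Bromine–lithium exchange, borylation and hydrolysis of the ate complex, the standard route to an arylboronic acid; the lithiated carbon has no ortho substituent, so the exchange is clean.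

Step 7
Reactants: 9 7-(benzyloxy)-4H-chromen-4-one; 13 [3,4,5-tris(benzyloxy)phenyl]boronic acid
Product: 14 (2S)-7-(benzyloxy)-2-[3,4,5-tris(benzyloxy)phenyl]chroman-4-one
Conditions: Pd(OCOCF3)2 (5 mol%), (R)-4-tert-butyl-2-(pyridin-2-yl)-4,5-dihydro-1,3-oxazole (6 mol%), NH4PF6 (30 mol%), H2O (5 equiv), ClCH2CH2Cl, 60 °C
Reagents that add atoms: none
Why: Asymmetric conjugate addition of an arylboronic acid to a chromone under divalent palladium with a pyridine–oxazoline ligand: the aryl group passes from boron to palladium, adds to C2 and the palladium enolate is protonated by water. C2 is set by the ligand, whose tert-butyl group blocks one face of the coordinated enone.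

Step 8
Reactants: 14 (2S)-7-(benzyloxy)-2-[3,4,5-tris(benzyloxy)phenyl]chroman-4-one
Product: 16 (2S)-7-(benzyloxy)-2-[3,4,5-tris(benzyloxy)phenyl]-2H-chromen-4-yl trifluoromethanesulfonate, via lithium enolate 15 (not isolated)
Conditions: LiN(SiMe3)2, THF, −78 °C, 15 min; then N-(5-chloropyridin-2-yl)bis(trifluoromethanesulfonyl)imide, −78 → −40 °C; aq. NH4Cl
Reagents that add atoms: N-(5-chloropyridin-2-yl)bis(trifluoromethanesulfonyl)imide, FC(F)(F)S(=O)(=O)N(c1ccc(Cl)cn1)S(=O)(=O)C(F)(F)F
Why: Kinetic enolisation at the only α-carbon and O-sulfonylation by a triflimide that reacts at −78 °C; the low temperature and short enolate lifetime hold back retro-oxa-Michael opening, so C2 is untouched.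

Step 9
Reactants: 16 (2S)-7-(benzyloxy)-2-[3,4,5-tris(benzyloxy)phenyl]-2H-chromen-4-yl trifluoromethanesulfonate; 7 2-[3,4,5-tris(benzyloxy)-2-(4,4,5,5-tetramethyl-1,3,2-dioxaborolan-2-yl)phenyl]-1,3-dioxolane
Product: 17 (2S)-7-(benzyloxy)-4-[2,3,4-tris(benzyloxy)-6-(1,3-dioxolan-2-yl)phenyl]-2-[3,4,5-tris(benzyloxy)phenyl]-2H-chromene
Conditions: Pd(OAc)2 (5 mol%), 2-dicyclohexylphosphino-2',6'-dimethoxybiphenyl (10 mol%), K3PO4, toluene/H2O, 60 °C, dark; 7 in 1.5-fold excess
Reagents that add atoms: none
Why: Suzuki–Miyaura coupling of an alkenyl triflate, which adds readily to zerovalent palladium, with a doubly ortho-substituted arylboronate; the bulky electron-rich biaryl phosphine is the ligand class made for such hindered transmetalations. Moderate temperature and exclusion of light guard C2 against electrocyclic opening of the 2H-chromene. Slow rotation about the new C4–E2 bond may show 17 as two rotamers, and both are carried on because this axis is no stereogenic element of the target.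

Step 10
Reactants: 17 (2S)-7-(benzyloxy)-4-[2,3,4-tris(benzyloxy)-6-(1,3-dioxolan-2-yl)phenyl]-2-[3,4,5-tris(benzyloxy)phenyl]-2H-chromene
Product: 19 (2R,3S,4S)-7-(benzyloxy)-4-[2,3,4-tris(benzyloxy)-6-(1,3-dioxolan-2-yl)phenyl]-2-[3,4,5-tris(benzyloxy)phenyl]chroman-3-ol, via C3-alkylborane 18 (not isolated)
Conditions: BH3·THF (4 equiv), THF, 0 °C → rt; then NaOH, H2O2, 0 °C → rt
Reagents that add atoms: hydrogen peroxide, OO
Why: Hydroboration–oxidation of a trisubstituted styrene-type alkene: boron goes to C3, the less substituted carbon, and B and H add syn on the face opposite ring B, which decides the face because ring E stands across the alkene plane and puts one ortho substituent on each side. Oxidation with retention puts O3 trans to ring B, and because H4 entered on the same face as boron, ring E lies trans to O3 and cis to ring B, which is the 2,3-trans-3,4-trans triad.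

Step 11
Reactants: 19 (2R,3S,4S)-7-(benzyloxy)-4-[2,3,4-tris(benzyloxy)-6-(1,3-dioxolan-2-yl)phenyl]-2-[3,4,5-tris(benzyloxy)phenyl]chroman-3-ol
Product: 20 (2R,3S,4S)-3,7-bis(benzyloxy)-4-[2,3,4-tris(benzyloxy)-6-(1,3-dioxolan-2-yl)phenyl]-2-[3,4,5-tris(benzyloxy)phenyl]chromane
Conditions: NaH, BnBr, Bu4NI (cat.), DMF, 0 °C → rt
Reagents that add atoms: benzyl bromide, BrCc1ccccc1
Why: Williamson etherification of the equatorial secondary alcohol; benzylating O3 now prevents lactol formation with the aldehyde of step 12 and a competing alkoxide addition to the enone in step 14.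

Step 12
Reactants: 20 (2R,3S,4S)-3,7-bis(benzyloxy)-4-[2,3,4-tris(benzyloxy)-6-(1,3-dioxolan-2-yl)phenyl]-2-[3,4,5-tris(benzyloxy)phenyl]chromane
Product: 21 3,4,5-tris(benzyloxy)-2-{(2R,3S,4S)-3,7-bis(benzyloxy)-2-[3,4,5-tris(benzyloxy)phenyl]chroman-4-yl}benzaldehyde
Conditions: 1 M HCl, THF, rt
Reagents that add atoms: water, O
Why: Acetal hydrolysis; the electron-rich aryl group stabilises the oxocarbenium ion, so dilute acid at room temperature is enough and the benzyl ethers and the C4–E2 bond are not at risk.

Step 13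
Reactants: 21 3,4,5-tris(benzyloxy)-2-{(2R,3S,4S)-3,7-bis(benzyloxy)-2-[3,4,5-tris(benzyloxy)phenyl]chroman-4-yl}benzaldehyde; 22 1-[4-(benzyloxy)-2-hydroxyphenyl]ethanone
Product: 24 (E)-1-[4-(benzyloxy)-2-hydroxyphenyl]-3-Ar*-prop-2-en-1-one, via aldol adduct 23 (not isolated)
Conditions: KOH (50% aq.), EtOH/THF, rt → 40 °C; then AcOH to pH 6 at 0 °C
Reagents that add atoms: none
Why: Claisen–Schmidt condensation: the ketone enolate adds to the non-enolisable aldehyde and the aldol loses water by E1cB to the conjugated (E)-enone. In strong base the product stays open as its phenoxide, and no stereocentre of the upper unit is acidic enough to be affected.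

Step 14
Reactants: 24 (E)-1-[4-(benzyloxy)-2-hydroxyphenyl]-3-Ar*-prop-2-en-1-one
Product: 25 (2S)-7-(benzyloxy)-2-Ar*-chroman-4-one
Conditions: 9-epi-quinine- or 9-epi-quinidine-derived 1-[3,5-bis(trifluoromethyl)phenyl]-3-(6'-methoxycinchonan-9-yl)thiourea (20 mol%; pseudo-enantiomer chosen for the C2'' configuration of 25), toluene, 40 °C
Reagents that add atoms: none
Why: The quinuclidine nitrogen takes the proton of the ring D phenol while the two thiourea N–H bonds hold the enone carbonyl, and the phenoxide adds to the β-carbon so that O1''–C2'' forms and ring F closes in a 6-endo-trig mode; proton transfer from the quinuclidinium to C3'' releases the flavanone. This is the organocatalytic asymmetric intramolecular oxa-Michael addition of 2'-hydroxychalcones to flavanones, the laboratory counterpart of the chalcone isomerase reaction. The one new stereocentre, C2'', is set by the enone face that the catalyst presents to the bound phenoxide; the stereotriad on E2 adds a 1,4-bias of its own, because the flavanyl group twists the enone out of the ring E plane and screens one face. The step needs facial selectivity at C2'' and chemoselectivity for the phenol. Chemoselectivity is secured because O3 is benzylated and the phenol is the only acidic nucleophile. Facial selectivity is backed by the fact that the two possible products are diastereomers and separable on silica. Because the addition is reversible, the unwanted C2'' epimer and unreacted 24 can be returned to the reaction, so a poor ratio costs throughput, not stereochemical purity. The electron-rich, ortho-substituted β-aryl group makes the enone a weak acceptor, hence the warm, long reaction.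

Step 15
Reactants: 25 (2S)-7-(benzyloxy)-2-Ar*-chroman-4-one
Product: 26 (2S)-7-(benzyloxy)-2-Ar*-4-[(trimethylsilyl)oxy]-2H-chromene
Conditions: Me3SiOTf (1.5 equiv), Et3N (3 equiv), CH2Cl2, 0 °C; pentane/aq. NaHCO3 work-up, used at once
Reagents that add atoms: trimethylsilyl trifluoromethanesulfonate, C[Si](C)(C)OS(=O)(=O)C(F)(F)F
Why: Soft enolisation: the carbonyl oxygen is silylated first and the amine then removes H3'', so no free enolate forms that could expel the ring D phenoxide, and C2'' keeps its configuration.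

Step 16
Reactants: 26 (2S)-7-(benzyloxy)-2-Ar*-4-[(trimethylsilyl)oxy]-2H-chromene
Product: 28 (2R,3R)-7-(benzyloxy)-3-hydroxy-2-Ar*-chroman-4-one, via silyloxy epoxide 27 (not isolated)
Conditions: dimethyldioxirane (1.2 equiv, acetone solution), CH2Cl2, −40 → 0 °C; then citric acid (cat.), THF/H2O, 0 °C
Reagents that add atoms: dimethyldioxirane, CC1(C)OO1
Why: Rubottom oxidation: the neutral dioxirane epoxidises the very electron-rich enol ether on the face opposite the bulky C2'' aryl group, and mild acid opens the silyloxy epoxide to the α-hydroxy ketone. O3'' therefore ends trans to ring E, which is also the more stable diequatorial arrangement; at low temperature the benzyl ethers and arenes react far more slowly than the enol ether.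

Step 17
Reactants: 28 (2R,3R)-7-(benzyloxy)-3-hydroxy-2-Ar*-chroman-4-one
Product: 29 (2R,3S,4S)-7-(benzyloxy)-2-Ar*-chromane-3,4-diol
Conditions: LiBH(s-Bu)3 (2.5 equiv), THF, −78 °C; aq. NH4Cl
Reagents that add atoms: none
Why: Reduction with a bulky trialkylborohydride, which attacks the carbonyl along the pseudo-equatorial path on the face away from the adjacent equatorial O3'' substituent, as in the cis-selective reductions of 2-substituted cyclohexanones, 2-substituted tetralones and 3-substituted chroman-4-ones. The new C4''–OH is therefore pseudo-axial and cis to the C3''–OH; the first equivalent of hydride is consumed by the free hydroxyl.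

Step 18
Reactants: 29 (2R,3S,4S)-7-(benzyloxy)-2-Ar*-chromane-3,4-diol
Product: 30 (2R,3S,4S)-2-{3,4,5-trihydroxy-2-[(2R,3S,4S)-3,7-dihydroxy-2-(3,4,5-trihydroxyphenyl)chroman-4-yl]phenyl}chromane-3,4,7-triol
Conditions: H2 (1 atm), Pd(OH)2/C, THF/MeOH, rt; filtered and concentrated under argon
Reagents that add atoms: none
Why: Hydrogenolysis of the nine benzyl ethers under neutral conditions; benzyl ethers cleave faster than the free secondary benzylic alcohol at C4'' and the hindered ring C–O bonds at C2 and C2'', and with no acid present the C4'' cation cannot form.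

## Compound list

1 | 3,4,5-trihydroxybenzaldehyde | O=Cc1cc(O)c(O)c(O)c1 | starting material
2 | 3,4,5-tris(benzyloxy)benzaldehyde | O=Cc1cc(OCc2ccccc2)c(OCc2ccccc2)c(OCc2ccccc2)c1 | intermediate
3 | 2-bromo-3,4,5-tris(benzyloxy)benzaldehyde | O=Cc1cc(OCc2ccccc2)c(OCc2ccccc2)c(OCc2ccccc2)c1Br | intermediate
4 | 2-[2-bromo-3,4,5-tris(benzyloxy)phenyl]-1,3-dioxolane | Brc1c(C2OCCO2)cc(OCc2ccccc2)c(OCc2ccccc2)c1OCc1ccccc1 | intermediate
5 | [2,3,4-tris(benzyloxy)-6-(1,3-dioxolan-2-yl)phenyl]lithium | [Li]c1c(C2OCCO2)cc(OCc2ccccc2)c(OCc2ccccc2)c1OCc1ccccc1 | intermediate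
6 | lithium isopropoxy(pinacolato)[2,3,4-tris(benzyloxy)-6-(1,3-dioxolan-2-yl)phenyl]borate | [Li+].CC(C)O[B-]1(OC(C)(C)C(C)(C)O1)c1c(C2OCCO2)cc(OCc2ccccc2)c(OCc2ccccc2)c1OCc1ccccc1 | intermediate
7 | 2-[3,4,5-tris(benzyloxy)-2-(4,4,5,5-tetramethyl-1,3,2-dioxaborolan-2-yl)phenyl]-1,3-dioxolane | CC1(C)OB(OC1(C)C)c1c(C2OCCO2)cc(OCc2ccccc2)c(OCc2ccccc2)c1OCc1ccccc1 | intermediate
8 | 7-hydroxy-4H-chromen-4-one | O=c1ccoc2cc(O)ccc12 | starting material
9 | 7-(benzyloxy)-4H-chromen-4-one | O=c1ccoc2cc(OCc3ccccc3)ccc12 | intermediate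
10 | 5-bromo-1,2,3-tris(benzyloxy)benzene | Brc1cc(OCc2ccccc2)c(OCc2ccccc2)c(OCc2ccccc2)c1 | starting material
11 | [3,4,5-tris(benzyloxy)phenyl]lithium | [Li]c1cc(OCc2ccccc2)c(OCc2ccccc2)c(OCc2ccccc2)c1 | intermediate
12 | lithium triisopropoxy[3,4,5-tris(benzyloxy)phenyl]borate | [Li+].CC(C)O[B-](OC(C)C)(OC(C)C)c1cc(OCc2ccccc2)c(OCc2ccccc2)c(OCc2ccccc2)c1 | intermediate
13 | [3,4,5-tris(benzyloxy)phenyl]boronic acid | OB(O)c1cc(OCc2ccccc2)c(OCc2ccccc2)c(OCc2ccccc2)c1 | intermediate
14 | (2S)-7-(benzyloxy)-2-[3,4,5-tris(benzyloxy)phenyl]chroman-4-one | c4ccccc4COc1ccc2c(c1)O[C@H](c1cc(OCc4ccccc4)c(OCc4ccccc4)c(OCc4ccccc4)c1)CC2=O | intermediate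
15 | lithium (2S)-7-(benzyloxy)-2-[3,4,5-tris(benzyloxy)phenyl]-2H-chromen-4-olate | c4ccccc4COc1ccc2c(c1)O[C@H](c1cc(OCc4ccccc4)c(OCc4ccccc4)c(OCc4ccccc4)c1)C=C2O[Li] | intermediate
16 | (2S)-7-(benzyloxy)-2-[3,4,5-tris(benzyloxy)phenyl]-2H-chromen-4-yl trifluoromethanesulfonate | c4ccccc4COc1ccc2c(c1)O[C@H](c1cc(OCc4ccccc4)c(OCc4ccccc4)c(OCc4ccccc4)c1)C=C2OS(=O)(=O)C(F)(F)F | intermediate
17 | (2S)-7-(benzyloxy)-4-[2,3,4-tris(benzyloxy)-6-(1,3-dioxolan-2-yl)phenyl]-2-[3,4,5-tris(benzyloxy)phenyl]-2H-chromene | c4ccccc4COc1ccc2c(c1)O[C@H](c1cc(OCc4ccccc4)c(OCc4ccccc4)c(OCc4ccccc4)c1)C=C2c1c(C3OCCO3)cc(OCc4ccccc4)c(OCc4ccccc4)c1OCc4ccccc4 | intermediate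
18 | 2,3-trans-3,4-trans C3-boryl (BH2) adduct of 17, boron trans to ring B and trans to ring E | c4ccccc4COc1ccc2c(c1)O[C@H](c1cc(OCc4ccccc4)c(OCc4ccccc4)c(OCc4ccccc4)c1)[C@@H](B)[C@@H]2c1c(C3OCCO3)cc(OCc4ccccc4)c(OCc4ccccc4)c1OCc4ccccc4 | intermediate
19 | (2R,3S,4S)-7-(benzyloxy)-4-[2,3,4-tris(benzyloxy)-6-(1,3-dioxolan-2-yl)phenyl]-2-[3,4,5-tris(benzyloxy)phenyl]chroman-3-ol | c4ccccc4COc1ccc2c(c1)O[C@H](c1cc(OCc4ccccc4)c(OCc4ccccc4)c(OCc4ccccc4)c1)[C@@H](O)[C@@H]2c1c(C3OCCO3)cc(OCc4ccccc4)c(OCc4ccccc4)c1OCc4ccccc4 | intermediate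
20 | (2R,3S,4S)-3,7-bis(benzyloxy)-4-[2,3,4-tris(benzyloxy)-6-(1,3-dioxolan-2-yl)phenyl]-2-[3,4,5-tris(benzyloxy)phenyl]chromane | c4ccccc4COc1ccc2c(c1)O[C@H](c1cc(OCc4ccccc4)c(OCc4ccccc4)c(OCc4ccccc4)c1)[C@@H](OCc4ccccc4)[C@@H]2c1c(C3OCCO3)cc(OCc4ccccc4)c(OCc4ccccc4)c1OCc4ccccc4 | intermediate
21 | 3,4,5-tris(benzyloxy)-2-{(2R,3S,4S)-3,7-bis(benzyloxy)-2-[3,4,5-tris(benzyloxy)phenyl]chroman-4-yl}benzaldehyde | c4ccccc4COc1ccc2c(c1)O[C@H](c1cc(OCc4ccccc4)c(OCc4ccccc4)c(OCc4ccccc4)c1)[C@@H](OCc4ccccc4)[C@@H]2c1c(C=O)cc(OCc4ccccc4)c(OCc4ccccc4)c1OCc4ccccc4 | intermediate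
22 | 1-[4-(benzyloxy)-2-hydroxyphenyl]ethanone | CC(=O)c1ccc(OCc2ccccc2)cc1O | starting material
23 | 1-[4-(benzyloxy)-2-hydroxyphenyl]-3-hydroxy-3-Ar*-propan-1-one (aldol adduct, carbinol centre undefined) | c4ccccc4COc1ccc2c(c1)O[C@H](c1cc(OCc4ccccc4)c(OCc4ccccc4)c(OCc4ccccc4)c1)[C@@H](OCc4ccccc4)[C@@H]2c1c(C(O)CC(=O)c2ccc(OCc4ccccc4)cc2O)cc(OCc4ccccc4)c(OCc4ccccc4)c1OCc4ccccc4 | intermediate
24 | (E)-1-[4-(benzyloxy)-2-hydroxyphenyl]-3-Ar*-prop-2-en-1-one | c4ccccc4COc1ccc2c(c1)O[C@H](c1cc(OCc4ccccc4)c(OCc4ccccc4)c(OCc4ccccc4)c1)[C@@H](OCc4ccccc4)[C@@H]2c1c(/C=C/C(=O)c2ccc(OCc4ccccc4)cc2O)cc(OCc4ccccc4)c(OCc4ccccc4)c1OCc4ccccc4 | intermediate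
25 | (2S)-7-(benzyloxy)-2-Ar*-chroman-4-one | c4ccccc4COc1ccc2c(c1)O[C@H](c1cc(OCc4ccccc4)c(OCc4ccccc4)c(OCc4ccccc4)c1)[C@@H](OCc4ccccc4)[C@@H]2c1c([C@H]2Oc3cc(OCc4ccccc4)ccc3C(=O)C2)cc(OCc4ccccc4)c(OCc4ccccc4)c1OCc4ccccc4 | intermediate
26 | (2S)-7-(benzyloxy)-2-Ar*-4-[(trimethylsilyl)oxy]-2H-chromene | c4ccccc4COc1ccc2c(c1)O[C@H](c1cc(OCc4ccccc4)c(OCc4ccccc4)c(OCc4ccccc4)c1)[C@@H](OCc4ccccc4)[C@@H]2c1c([C@H]2Oc3cc(OCc4ccccc4)ccc3C(O[Si](C)(C)C)=C2)cc(OCc4ccccc4)c(OCc4ccccc4)c1OCc4ccccc4 | intermediate
27 | 3'',4''-epoxide of 26, oxirane oxygen on the face opposite Ar*, trimethylsilyloxy group on C4'' | c4ccccc4COc1ccc2c(c1)O[C@H](c1cc(OCc4ccccc4)c(OCc4ccccc4)c(OCc4ccccc4)c1)[C@@H](OCc4ccccc4)[C@@H]2c1c([C@H]2Oc3cc(OCc4ccccc4)ccc3[C@]5(O[Si](C)(C)C)O[C@@H]52)cc(OCc4ccccc4)c(OCc4ccccc4)c1OCc4ccccc4 | intermediate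
28 | (2R,3R)-7-(benzyloxy)-3-hydroxy-2-Ar*-chroman-4-one | c4ccccc4COc1ccc2c(c1)O[C@H](c1cc(OCc4ccccc4)c(OCc4ccccc4)c(OCc4ccccc4)c1)[C@@H](OCc4ccccc4)[C@@H]2c1c([C@H]2Oc3cc(OCc4ccccc4)ccc3C(=O)[C@@H]2O)cc(OCc4ccccc4)c(OCc4ccccc4)c1OCc4ccccc4 | intermediate
29 | (2R,3S,4S)-7-(benzyloxy)-2-Ar*-chromane-3,4-diol (2,3-trans-3,4-cis) | c4ccccc4COc1ccc2c(c1)O[C@H](c1cc(OCc4ccccc4)c(OCc4ccccc4)c(OCc4ccccc4)c1)[C@@H](OCc4ccccc4)[C@@H]2c1c([C@H]2Oc3cc(OCc4ccccc4)ccc3[C@H](O)[C@@H]2O)cc(OCc4ccccc4)c(OCc4ccccc4)c1OCc4ccccc4 | intermediate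
30 | (2R,3S,4S)-2-{3,4,5-trihydroxy-2-[(2R,3S,4S)-3,7-dihydroxy-2-(3,4,5-trihydroxyphenyl)chroman-4-yl]phenyl}chromane-3,4,7-triol | Oc1ccc2c(c1)O[C@H](c1cc(O)c(O)c(O)c1)[C@@H](O)[C@@H]2c1c([C@H]2Oc3cc(O)ccc3[C@H](O)[C@@H]2O)cc(O)c(O)c1O | target

## Step count and least certain steps

Total: 18 steps. Longest linear sequence: 14 steps (steps 1 to 4, then 9 to 18).

**Step 14 (key step).** The most likely failure is poor facial selectivity at C2'', or slow conversion. The enone is a weak acceptor, the huge ortho substituent may keep the catalyst from organising the transition state, and the bias of the upper stereotriad may oppose the catalyst. The first remedy is separation and recycling of the epimer. The fallback changes how ring F is closed. It sets out from 21 and rejoins the route at 28. Ketone 22 is converted with chloromethyl methyl ether and i-Pr2NEt into 1-[4-(benzyloxy)-2-(methoxymethoxy)phenyl]ethanone F1. Claisen–Schmidt condensation of F1 with 21 gives the 2'-O-methoxymethyl chalcone (E)-1-[4-(benzyloxy)-2-(methoxymethoxy)phenyl]-3-Ar*-prop-2-en-1-one F2. Juliá–Colonna epoxidation of F2 with poly-L-leucine, urea–hydrogen peroxide and DBU in THF, expected to favour the (αR,βS) series, gives the trans-epoxide [4-(benzyloxy)-2-(methoxymethoxy)phenyl][(2R,3S)-3-Ar*-oxiran-2-yl]methanone F3, separable from its diastereomer. HCl in MeOH/THF then removes the methoxymethyl group of F3, and the freed phenol opens the epoxide at the benzylic carbon with inversion. This forms O1''–C2'' and gives the trans-dihydroflavonol 28 directly, bypassing steps 14 to 16.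

**Step 8.** The lithium enolate may expel the ring A phenoxide (retro-oxa-Michael), and reclosure would erode the configuration at C2. The fallback avoids an enolate. It sets out from 14 and 4 and rejoins at 17. Aryllithium 5, made from 4 as in step 4, is transmetalated with anhydrous CeCl3 and added to the ketone of 14 at −78 °C; organocerium reagents add to enolisable ketones without deprotonating them. This gives the tertiary benzylic alcohol (2S)-7-(benzyloxy)-4-[2,3,4-tris(benzyloxy)-6-(1,3-dioxolan-2-yl)phenyl]-2-[3,4,5-tris(benzyloxy)phenyl]chroman-4-ol F4, either C4 epimer serving equally. Dehydration of F4 with methyl N-(triethylammoniosulfonyl)carbamate then gives 17, so steps 8 and 9 are both bypassed.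

**Step 9.** Transmetalation of the doubly ortho-substituted boronate may be slower than its protodeboronation, and prolonged heating invites racemisation of the 2H-chromene by electrocyclic ring opening. The fallback reverses the roles of the partners. It sets out from 16 and rejoins at 17. Miyaura borylation of 16 with B2pin2, PdCl2(dppf) and KOAc in dioxane gives the alkenylboronate (2S)-2-{7-(benzyloxy)-2-[3,4,5-tris(benzyloxy)phenyl]-2H-chromen-4-yl}-4,4,5,5-tetramethyl-1,3,2-dioxaborolane F5. F5 is then coupled with aryl bromide 4 under Pd(OAc)2, the same biaryl phosphine and K3PO4, so the sluggish partner becomes the electrophile and the boron sits on the unhindered alkenyl carbon.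

**Step 17.** The risk is competing axial hydride delivery, which would give the 3'',4''-trans diol. The ring is flattened and has only one axial hydrogen on the opposing face, so the preference for equatorial attack may be smaller than in cyclohexanones. The fallback makes the cis relationship by syn addition. It sets out from 25 and rejoins at 29. NaBH4 in MeOH/THF reduces 25 to the 2,4-cis flavan-4-ol (2S,4S)-7-(benzyloxy)-2-Ar*-chroman-4-ol F6. Dehydration of F6 with methyl N-(triethylammoniosulfonyl)carbamate gives the flav-3-ene (2S)-7-(benzyloxy)-2-Ar*-2H-chromene F7. Dihydroxylation of F7 with catalytic OsO4 and N-methylmorpholine N-oxide on the face opposite Ar* gives 29, bypassing steps 15 to 17.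

**Step 18.** The risk is over-reduction: hydrogenolysis of the C4''–OH bond once the ring D oxygen is free and electron-releasing, and air oxidation of the product during isolation. The fallback reverses the order of deprotection and reduction. It sets out from 28 and rejoins at 30. Hydrogenolysis of 28, which has no benzylic alcohol, gives the free-phenolic dihydroflavonol (2R,3R)-3,7-dihydroxy-2-{3,4,5-trihydroxy-2-[(2R,3S,4S)-3,7-dihydroxy-2-(3,4,5-trihydroxyphenyl)chroman-4-yl]phenyl}chroman-4-one F8. NaBH4 in EtOH reduces F8, expected mainly to the 3'',4''-trans diol (2R,3S,4R)-2-{3,4,5-trihydroxy-2-[(2R,3S,4S)-3,7-dihydroxy-2-(3,4,5-trihydroxyphenyl)chroman-4-yl]phenyl}chromane-3,4,7-triol F9. Brief treatment of F9 with dilute aqueous acetic acid epimerises C4'' through the stabilised benzylic cation, and 30 is separated from remaining F9 by reversed-phase chromatography.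

## Further compounds

F1 | step 14 | 1-[4-(benzyloxy)-2-(methoxymethoxy)phenyl]ethanone | CC(=O)c1ccc(OCc2ccccc2)cc1OCOC
F2 | step 14 | (E)-1-[4-(benzyloxy)-2-(methoxymethoxy)phenyl]-3-Ar*-prop-2-en-1-one | c4ccccc4COc1ccc2c(c1)O[C@H](c1cc(OCc4ccccc4)c(OCc4ccccc4)c(OCc4ccccc4)c1)[C@@H](OCc4ccccc4)[C@@H]2c1c(/C=C/C(=O)c2ccc(OCc4ccccc4)cc2OCOC)cc(OCc4ccccc4)c(OCc4ccccc4)c1OCc4ccccc4
F3 | step 14 | [4-(benzyloxy)-2-(methoxymethoxy)phenyl][(2R,3S)-3-Ar*-oxiran-2-yl]methanone (trans-epoxide, αR,βS) | c4ccccc4COc1ccc2c(c1)O[C@H](c1cc(OCc4ccccc4)c(OCc4ccccc4)c(OCc4ccccc4)c1)[C@@H](OCc4ccccc4)[C@@H]2c1c([C@@H]5O[C@H]5C(=O)c2ccc(OCc4ccccc4)cc2OCOC)cc(OCc4ccccc4)c(OCc4ccccc4)c1OCc4ccccc4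
F4 | step 8 | (2S)-7-(benzyloxy)-4-[2,3,4-tris(benzyloxy)-6-(1,3-dioxolan-2-yl)phenyl]-2-[3,4,5-tris(benzyloxy)phenyl]chroman-4-ol (either C4 epimer) | c4ccccc4COc1ccc2c(c1)O[C@H](c1cc(OCc4ccccc4)c(OCc4ccccc4)c(OCc4ccccc4)c1)CC2(O)c1c(C3OCCO3)cc(OCc4ccccc4)c(OCc4ccccc4)c1OCc4ccccc4
F5 | step 9 | (2S)-2-{7-(benzyloxy)-2-[3,4,5-tris(benzyloxy)phenyl]-2H-chromen-4-yl}-4,4,5,5-tetramethyl-1,3,2-dioxaborolane | c4ccccc4COc1ccc2c(c1)O[C@H](c1cc(OCc4ccccc4)c(OCc4ccccc4)c(OCc4ccccc4)c1)C=C2B1OC(C)(C)C(C)(C)O1
F6 | step 17 | (2S,4S)-7-(benzyloxy)-2-Ar*-chroman-4-ol (2,4-cis) | c4ccccc4COc1ccc2c(c1)O[C@H](c1cc(OCc4ccccc4)c(OCc4ccccc4)c(OCc4ccccc4)c1)[C@@H](OCc4ccccc4)[C@@H]2c1c([C@H]2Oc3cc(OCc4ccccc4)ccc3[C@@H](O)C2)cc(OCc4ccccc4)c(OCc4ccccc4)c1OCc4ccccc4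
F7 | step 17 | (2S)-7-(benzyloxy)-2-Ar*-2H-chromene | c4ccccc4COc1ccc2c(c1)O[C@H](c1cc(OCc4ccccc4)c(OCc4ccccc4)c(OCc4ccccc4)c1)[C@@H](OCc4ccccc4)[C@@H]2c1c([C@H]2Oc3cc(OCc4ccccc4)ccc3C=C2)cc(OCc4ccccc4)c(OCc4ccccc4)c1OCc4ccccc4
F8 | step 18 | (2R,3R)-3,7-dihydroxy-2-{3,4,5-trihydroxy-2-[(2R,3S,4S)-3,7-dihydroxy-2-(3,4,5-trihydroxyphenyl)chroman-4-yl]phenyl}chroman-4-one | Oc1ccc2c(c1)O[C@H](c1cc(O)c(O)c(O)c1)[C@@H](O)[C@@H]2c1c([C@H]2Oc3cc(O)ccc3C(=O)[C@@H]2O)cc(O)c(O)c1O
F9 | step 18 | (2R,3S,4R)-2-{3,4,5-trihydroxy-2-[(2R,3S,4S)-3,7-dihydroxy-2-(3,4,5-trihydroxyphenyl)chroman-4-yl]phenyl}chromane-3,4,7-triol (3'',4''-trans epimer of the target) | Oc1ccc2c(c1)O[C@H](c1cc(O)c(O)c(O)c1)[C@@H](O)[C@@H]2c1c([C@H]2Oc3cc(O)ccc3[C@@H](O)[C@@H]2O)cc(O)c(O)c1O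
A1 | alternative 1 | racemic 4,5,6-tris(benzyloxy)-3-[4-(benzyloxy)-2-(methoxymethoxy)phenyl]isobenzofuran-1(3H)-one | O=C1OC(c2ccc(OCc4ccccc4)cc2OCOC)c2c(OCc4ccccc4)c(OCc4ccccc4)c(OCc4ccccc4)cc12
A2 | alternative 1 | 3,4,5-tris(benzyloxy)-2-(trimethylsilyl)phenyl trifluoromethanesulfonate | C[Si](C)(C)c1c(OS(=O)(=O)C(F)(F)F)cc(OCc2ccccc2)c(OCc2ccccc2)c1OCc1ccccc1
A3 | alternative 1 | 4-(benzyloxy)-2-(methoxymethoxy)benzaldehyde | O=Cc1ccc(OCc2ccccc2)cc1OCOC
A4 | alternative 2 | (2S)-7-(benzyloxy)-2-[2-bromo-3,4,5-tris(benzyloxy)phenyl]-2H-chromene | Brc1c([C@H]2Oc3cc(OCc4ccccc4)ccc3C=C2)cc(OCc4ccccc4)c(OCc4ccccc4)c1OCc4ccccc4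
A5 | alternative 2 | (2R,3S,4S)-7-(benzyloxy)-2-[2-bromo-3,4,5-tris(benzyloxy)phenyl]chromane-3,4-diol (2,3-trans-3,4-cis) | Brc1c([C@H]2Oc3cc(OCc4ccccc4)ccc3[C@H](O)[C@@H]2O)cc(OCc4ccccc4)c(OCc4ccccc4)c1OCc4ccccc4
A6 | alternative 3 | racemic 5-(benzyloxy)-2-{[6-bromo-2,3,4-tris(benzyloxy)phenyl](hydroxy)methyl}phenol | OC(c1ccc(OCc2ccccc2)cc1O)c1c(Br)cc(OCc2ccccc2)c(OCc2ccccc2)c1OCc1ccccc1
A7 | alternative 3 | (E)-4,4,5,5-tetramethyl-2-[3,4,5-tris(benzyloxy)styryl]-1,3,2-dioxaborolane | CC1(C)OB(/C=C/c2cc(OCc3ccccc3)c(OCc3ccccc3)c(OCc3ccccc3)c2)OC1(C)C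
A8 | alternative 3 | (2R,3S,4S)-7-(benzyloxy)-4-[6-bromo-2,3,4-tris(benzyloxy)phenyl]-2-[3,4,5-tris(benzyloxy)phenyl]chroman-3-ol (2,3-trans-3,4-trans) | c4ccccc4COc1ccc2c(c1)O[C@H](c1cc(OCc4ccccc4)c(OCc4ccccc4)c(OCc4ccccc4)c1)[C@@H](O)[C@@H]2c1c(Br)cc(OCc4ccccc4)c(OCc4ccccc4)c1OCc4ccccc4
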